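The runs are simulated for an exercise; noise was put on by code.

Start from the amounts. In the north-west run, c(substrate) of 0.10 M and c(other conformer) of 0.050 M make substrate 66.7% of the charge, and every reading below is a percentage of that charge.

| flask | substrate | other conformer | temperature | remark | time |
|---|---|---|---|---|---|
| north-west | 0.10 M | 0.050 M | 35 °C | run made earlier |  |
| epsilon | 0.050 M | 0.0500 M | 35 °C |  | 2.5 min |
| beta | 0.050 M | 0.0500 M | 5 °C |  | 2.5 min |
| alpha | 0.050 M | 0.0500 M | 20 °C |  | 2.5 min |
| gamma | 0.050 M | 0.0500 M | 50 °C |  | 2.5 min |

north-west run (percent of the substrate and other conformer together charged)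

| time / s | target / % | substrate / % |
|---|---|---|
| 10.0 | 28.5 | 28.2 |
| 12.0 | 32.0 | 23.8 |
| 15.0 | 35.7 | 17.9 |

(standard deviation of a reading: 0.5 percentage points)

- the earlier runs were read with a standard deviation of 0.5 percentage points
- in a conversion other conformer counts as not yet reacted; third conformer counts as reacted
- the earlier runs do not show what temperature does; that part of a forecast is a guess

- the flask with the highest amount of target, in percent of the substrate and other conformer together charged ("all alike" if they lie within 1.5 percentage points) (epsilon / beta / alpha / gamma / all alike)
- final target, as a percentage of the substrate and other conformer together charged, in epsilon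
- final target, as a percentage of the substrate and other conformer together charged, in beta
- final target, as a percentage of the substrate and other conformer together charged, in alpha
- final target, as a percentage of the substrate and other conformer together charged, in gamma

Read the table row by row and subtract. At 10.0 s the substrate has lost 38 percentage points while target stands at 28.5%, a ratio of 0.741. At 12.0 s the ratio is 0.747. The ratio barely moves while the loss grows, so carry one number from the last row, 0.732: call it f, the target won per substrate lost, the selectivity for target.

Now read the substrate column. From first row to last the north-west run reads a rate constant of 0.0909 /s, a lifetime of 11.0 s. Epsilon runs for 2.5 min at 35 °C, which is 13.6 of these lifetimes, so on this reckoning nearly all of its substrate goes, the time being long against the lifetime. Epsilon's charge is 50.0% substrate, so I commit to 36.6% target there, counting nothing through the other conformer, on which the rows are silent. The runs don't show what temperature does, so for beta, alpha and gamma I carry the rule over as a guess: target equals f, read at 35 °C, times substrate lost.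

The forecast names gamma, with 38% in epsilon, 24% in beta, 36% in alpha and 39% in gamma, and says: “Temperature is a guess”.

The flasks give 27.5% in epsilon, 19.9% in beta, 36.3% in alpha and 27.1% in gamma, so alpha holds the most. Epsilon ends 9.1 points below my figure, with 13.1% of isomer of the product B beside its target.

    substrate → target (k = 0.0660 /s, Ea = 69.0 kJ/mol)
    substrate ⇌ other conformer (K = 1.30, k = 0.0250 /s, Ea = 86.0 kJ/mol, ΔH = −90.0 kJ/mol)
    2 other conformer → self-condensation product (k = 4.30 /M/s, Ea = 55.0 kJ/mol)
    other conformer → isomer of the product A (k = 0.0710 /s, Ea = 79.0 kJ/mol)
    target ⇌ isomer of the product B (K = 2.70, k = 0.00310 /s, Ea = 97.0 kJ/mol, ΔH = −53.0 kJ/mol)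
    other conformer ⇌ dormant form (K = 0.480, k = 0.0530 /s, Ea = 79.0 kJ/mol, ΔH = 17.0 kJ/mol)
    other conformer ⇌ third conformer (K = 0.380, k = 0.00870 /s, Ea = 87.0 kJ/mol, ΔH = −22.0 kJ/mol)
    third conformer → third product (k = 0.0530 /s, Ea = 71.0 kJ/mol)
    (constants at 35 °C)

Now test the rule at 5 °C. Beta still holds 26.3% substrate at 2.50 min, so it has lost 24 points, and its target makes f read 0.841, higher than the 0.732 from the north-west run. Carry that beta value to the neighbouring flask, which is beta with 0.12 M of substrate. Its charge is 70.6% substrate and 37.1% remains, so it has lost 33 points, and f gives 28.1% target. At 2.50 min that flask holds 28.1% target.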